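The strategy rests on disconnecting the aryl ether bond O1–C8a of the dihydropyran ring, which lies para to the acyl-bearing carbon C6 of ring A. One palladium-catalysed intramolecular C–O coupling forms this bond and closes the chroman from benzaldehyde 8. Compound 8 carries chlorine on the future C8a, a 3-hydroxy-3-methylbutyl chain on the neighbouring carbon and MOM ethers on both oxygens flanking the formyl group. Since only that carbon bears a leaving group, the pyran oxygen cannot end up ortho to the acyl group. Aldehyde 9 then takes up the ring B 2-arylethyl Grignard reagent; oxidation and acidic MOM cleavage deliver the dihydrochalcone.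

Key step: step 5

Remarks on the chemistry (assumptions and corrections):
- Numbering: chroman numbering (O1, C2 to C8a) is used; ring A is the benzene ring of the chroman and ring B is the other arene. The target has no stereocentre; the only one on the way (carbinol 21) is racemic and is removed in step 13.
- Ring B carries its free hydroxyl meta and its methoxy para to the side chain, with the prenyl group ortho to the methoxy. A 5-bromovanillin pattern (4-hydroxy-3-methoxy, bromine next to the hydroxyl) would put the methyl group on the wrong oxygen. Bromocatechol 10 is therefore methylated at O4 only; 10 is assumed to be commercially available and is otherwise one step from 5-bromovanillin (AlCl3, pyridine).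
- In the coupling, O1 is the oxygen of the side-chain alcohol, and the group on C8a is lost. A chloride is used there instead of a sulfonate ester, for two reasons: mono-sulfonylation of a 3-alkyl-2,4,6-trihydroxybenzaldehyde would have to distinguish the para hydroxyl from the free ortho hydroxyl, and an aryl sulfonate para to a formyl group is easily cleaved by base.
- The tertiary alcohol is brought in ready-made, so no alkene hydration has to be run beside an oxidisable formyl group.

Step 1
Reactants: 1 5-chlororesorcinol
Product: 2 1-chloro-3,5-bis(methoxymethoxy)benzene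
Conditions: MOMCl (2.4 equiv), i-Pr2NEt (3 equiv), CH2Cl2, 0 °C → rt
Reagents that add atoms: chloromethyl methyl ether, COCCl
Why: Base-mediated O-alkylation of both phenols (MOM protection) should give the bis-acetal, which is stable to base, organometallic reagents and palladium and later provides the two directing groups for metalation.

Step 2
Reactants: 2 1-chloro-3,5-bis(methoxymethoxy)benzene
Product: 3 2-bromo-1-chloro-3,5-bis(methoxymethoxy)benzene
Conditions: NBS (1.0 equiv), MeCN, 0 °C → rt, dark
Reagents that add atoms: N-bromosuccinimide, O=C1CCC(=O)N1Br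
Why: Electrophilic aromatic bromination of a 1,3-dialkoxyarene should go para to one alkoxy group and ortho to the other (C2, equivalent to C6) rather than into the doubly flanked position between the acetal oxygens, so bromine is placed next to chlorine.

Step 3
Reactants: 3 2-bromo-1-chloro-3,5-bis(methoxymethoxy)benzene; 4 2-methylbut-3-en-2-ol
Product: 6 4-[2-chloro-4,6-bis(methoxymethoxy)phenyl]-2-methylbutan-2-ol, via alkylborane 5 (not isolated)
Conditions: 4 (1.5 equiv), 9-BBN, THF, 0 °C → rt; then 3, Pd(dppf)Cl2 (dppf = 1,1'-bis(diphenylphosphino)ferrocene, 5 mol%), K3PO4 (3 M aq), THF/DMF, 70 °C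
Reagents that add atoms: none
Why: Anti-Markovnikov hydroboration of the terminal alkene followed by B-alkyl Suzuki–Miyaura coupling should join the primary carbon to the arene at the C–Br bond, which adds to zerovalent palladium much faster than the unactivated C–Cl bond, and the free tertiary alcohol is tolerated under aqueous phosphate.

Step 4
Reactants: 6 4-[2-chloro-4,6-bis(methoxymethoxy)phenyl]-2-methylbutan-2-ol
Product: 8 4-chloro-3-(3-hydroxy-3-methylbutyl)-2,6-bis(methoxymethoxy)benzaldehyde, via dilithiated arene 7 (not isolated)
Conditions: n-BuLi (2.3 equiv), THF, −78 → 0 °C; DMF, −78 °C → rt; aq NH4Cl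
Reagents that add atoms: N,N-dimethylformamide, CN(C)C=O
Why: After deprotonation of the alcohol, directed ortho-metalation should take place at the ring C–H flanked by the two MOM ethers (cooperative directing groups, meta to chlorine so that no aryne can form), and formylation of the aryllithium with DMF places the aldehyde para to chlorine.

Step 5
Reactants: 8 4-chloro-3-(3-hydroxy-3-methylbutyl)-2,6-bis(methoxymethoxy)benzaldehyde
Product: 9 5,7-bis(methoxymethoxy)-2,2-dimethyl-3,4-dihydro-2H-chromene-6-carbaldehyde
Conditions: Pd2(dba)3 (dba = dibenzylideneacetone, 1.5 mol%), t-BuXPhos (2-di-tert-butylphosphino-2',4',6'-triisopropylbiphenyl, 4 mol%), Cs2CO3 (1.5 equiv), toluene, 80 °C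
Reagents that add atoms: none
Why: Zerovalent palladium carrying the bulky di-tert-butylbiarylphosphine should insert into the C8a–Cl bond, which the para formyl group activates; Cs2CO3 then deprotonates the coordinated tertiary alcohol to give a seven-membered aryl(alkoxo) chelate of divalent palladium, and C–O reductive elimination forms O1–C8a. The closest known reaction type is the Buchwald–Hartwig-type intramolecular etherification of aryl halides with tertiary alcohols, which is established for 2,2-dialkylchromans. The one ring formed, the dihydropyran, is closed as a six-membered cyclic ether by reductive elimination from that seven-membered palladacycle, the oxygen ending on the arene carbon ortho to its three-carbon tether. No stereocentre is created. The step needs regiocontrol (O1 on C8a, para to the formyl carbon) and chemoselectivity against hydrodechlorination. The first is secured because chlorine marks the only reactive arene carbon and both phenolic oxygens are capped as MOM ethers; the second because the tertiary alkoxide has no β-hydrogen and the electron-poor aryl group speeds reductive elimination.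

Step 6
Reactants: 10 3-bromo-4,5-dihydroxybenzaldehyde
Product: 11 3-bromo-5-hydroxy-4-methoxybenzaldehyde
Conditions: MeI (1.1 equiv), Li2CO3 (1.2 equiv), DMF, 40 °C
Reagents that add atoms: iodomethane, CI
Why: Williamson methylation under a weak base should be regioselective because only the hydroxyl para to the formyl group and ortho to bromine is acidic enough to be ionised, which sets the 3-hydroxy-4-methoxy pattern of ring B.

Step 7
Reactants: 11 3-bromo-5-hydroxy-4-methoxybenzaldehyde
Product: 12 3-bromo-4-methoxy-5-(methoxymethoxy)benzaldehyde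
Conditions: MOMCl (1.3 equiv), i-Pr2NEt (1.5 equiv), CH2Cl2, 0 °C → rt
Reagents that add atoms: chloromethyl methyl ether, COCCl
Why: MOM protection of the remaining phenol (O-alkylation) masks the acidic proton for the organomagnesium steps and allows one common deprotection at the end.

Step 8
Reactants: 12 3-bromo-4-methoxy-5-(methoxymethoxy)benzaldehyde
Product: 13 1-bromo-5-ethenyl-2-methoxy-3-(methoxymethoxy)benzene
Conditions: Ph3PCH3Br (1.3 equiv), KOt-Bu (1.25 equiv), THF, 0 °C → rt
Reagents that add atoms: methyltriphenylphosphonium bromide, C[P+](c1ccccc1)(c1ccccc1)c1ccccc1.[Br-]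
Why: Wittig methylenation of the non-enolisable aryl aldehyde should give the styrene, which supplies both side-chain carbons and removes the electrophilic formyl group before the aryl bromide is metalated.

Step 9
Reactants: 13 1-bromo-5-ethenyl-2-methoxy-3-(methoxymethoxy)benzene; 14 prenyl bromide (1-bromo-3-methylbut-2-ene)
Product: 16 5-ethenyl-2-methoxy-1-(methoxymethoxy)-3-(3-methylbut-2-en-1-yl)benzene, via arylmagnesium bromide 15 (not isolated)
Conditions: Mg turnings, LiCl, THF, rt; then CuI (5 mol%), 14 (1.2 equiv), 0 °C
Reagents that add atoms: none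
Why: LiCl-assisted magnesium insertion into the aryl bromide should give an arylmagnesium halide that leaves the vinyl group alone, and copper-catalysed allylic substitution on prenyl bromide takes place at the primary carbon (attack at the tertiary terminus would build a quaternary centre), giving the linear prenyl arene.

Step 10
Reactants: 16 5-ethenyl-2-methoxy-1-(methoxymethoxy)-3-(3-methylbut-2-en-1-yl)benzene
Product: 18 2-[4-methoxy-3-(methoxymethoxy)-5-(3-methylbut-2-en-1-yl)phenyl]ethan-1-ol, via alkylborane 17 (not isolated)
Conditions: 9-BBN (1.1 equiv), THF, 0 °C → rt; then NaOH (aq), H2O2, 0 °C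
Reagents that add atoms: hydrogen peroxide, OO
Why: Hydroboration–oxidation with the bulky borane 9-BBN should be selective for the monosubstituted styrene alkene over the trisubstituted prenyl alkene and places boron, then hydroxyl, on the terminal carbon (anti-Markovnikov).

Step 11
Reactants: 18 2-[4-methoxy-3-(methoxymethoxy)-5-(3-methylbut-2-en-1-yl)phenyl]ethan-1-ol
Product: 19 5-(2-bromoethyl)-2-methoxy-1-(methoxymethoxy)-3-(3-methylbut-2-en-1-yl)benzene
Conditions: CBr4 (1.2 equiv), PPh3 (1.25 equiv), CH2Cl2, 0 °C
Reagents that add atoms: carbon tetrabromide, BrC(Br)(Br)Br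
Why: The Appel reaction should convert the primary alcohol into the bromide under neutral conditions that spare the MOM acetal and the prenyl alkene.

Step 12
Reactants: 19 5-(2-bromoethyl)-2-methoxy-1-(methoxymethoxy)-3-(3-methylbut-2-en-1-yl)benzene; 9 5,7-bis(methoxymethoxy)-2,2-dimethyl-3,4-dihydro-2H-chromene-6-carbaldehyde
Product: 21 1-[5,7-bis(methoxymethoxy)-2,2-dimethyl-3,4-dihydro-2H-chromen-6-yl]-3-[4-methoxy-3-(methoxymethoxy)-5-(3-methylbut-2-en-1-yl)phenyl]propan-1-ol (racemic), via alkylmagnesium bromide 20 (not isolated)
Conditions: 19, Mg turnings, THF, rt → 40 °C; then 9, THF, −20 → 0 °C; aq NH4Cl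
Reagents that add atoms: none
Why: Magnesium insertion into the primary bromide and Grignard addition to the formyl group should form the C–C bond of the three-carbon bridge; the carbinol stereocentre forms without control as a racemate, which does not matter because step 13 removes it.

Step 13
Reactants: 21 1-[5,7-bis(methoxymethoxy)-2,2-dimethyl-3,4-dihydro-2H-chromen-6-yl]-3-[4-methoxy-3-(methoxymethoxy)-5-(3-methylbut-2-en-1-yl)phenyl]propan-1-ol
Product: 22 1-[5,7-bis(methoxymethoxy)-2,2-dimethyl-3,4-dihydro-2H-chromen-6-yl]-3-[4-methoxy-3-(methoxymethoxy)-5-(3-methylbut-2-en-1-yl)phenyl]propan-1-one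
Conditions: DMP (Dess–Martin periodinane, 1.3 equiv), CH2Cl2, 0 °C → rt
Reagents that add atoms: none
Why: Dess–Martin oxidation of the secondary benzylic alcohol to the aryl ketone should proceed under near-neutral conditions that leave the MOM acetals, the chroman and the prenyl alkene untouched.

Step 14
Reactants: 22 1-[5,7-bis(methoxymethoxy)-2,2-dimethyl-3,4-dihydro-2H-chromen-6-yl]-3-[4-methoxy-3-(methoxymethoxy)-5-(3-methylbut-2-en-1-yl)phenyl]propan-1-one
Product: 23 1-(5,7-dihydroxy-2,2-dimethyl-3,4-dihydro-2H-chromen-6-yl)-3-[3-hydroxy-4-methoxy-5-(3-methylbut-2-en-1-yl)phenyl]propan-1-one (CNP0408176.0)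
Conditions: HCl (3 M aq)/MeOH, rt → 40 °C
Reagents that add atoms: none
Why: Acid-catalysed acetal exchange with methanol (MOM cleavage) should free all three phenols, while the prenyl group on ring B has no neighbouring hydroxyl to cyclise onto and the mild temperature avoids addition to its alkene.

Compound list
1 | 5-chlororesorcinol (5-chlorobenzene-1,3-diol) | Oc1cc(O)cc(Cl)c1 | starting material
2 | 1-chloro-3,5-bis(methoxymethoxy)benzene | COCOc1cc(Cl)cc(OCOC)c1 | intermediate
3 | 2-bromo-1-chloro-3,5-bis(methoxymethoxy)benzene | COCOc1cc(Cl)c(Br)c(OCOC)c1 | intermediate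
4 | 2-methylbut-3-en-2-ol | C=CC(C)(C)O | starting material
5 | 9-(3-hydroxy-3-methylbutyl)-9-borabicyclo[3.3.1]nonane (not isolated) | CC(C)(O)CCB1C2CCCC1CCC2 | intermediate
6 | 4-[2-chloro-4,6-bis(methoxymethoxy)phenyl]-2-methylbutan-2-ol | COCOc1cc(Cl)c(CCC(C)(C)O)c(OCOC)c1 | intermediate
7 | lithium 4-[2-chloro-5-lithio-4,6-bis(methoxymethoxy)phenyl]-2-methylbutan-2-olate (not isolated) | COCOc1cc(Cl)c(CCC(C)(C)O[Li])c(OCOC)c1[Li] | intermediate
8 | 4-chloro-3-(3-hydroxy-3-methylbutyl)-2,6-bis(methoxymethoxy)benzaldehyde | O=Cc1c(OCOC)cc(Cl)c(CCC(C)(C)O)c1OCOC | intermediate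
9 | 5,7-bis(methoxymethoxy)-2,2-dimethyl-3,4-dihydro-2H-chromene-6-carbaldehyde | O=Cc1c(OCOC)cc2c(c1OCOC)CCC(C)(C)O2 | intermediate
10 | 3-bromo-4,5-dihydroxybenzaldehyde | O=Cc1cc(O)c(O)c(Br)c1 | starting material
11 | 3-bromo-5-hydroxy-4-methoxybenzaldehyde | O=Cc1cc(O)c(OC)c(Br)c1 | intermediate
12 | 3-bromo-4-methoxy-5-(methoxymethoxy)benzaldehyde | O=Cc1cc(OCOC)c(OC)c(Br)c1 | intermediate
13 | 1-bromo-5-ethenyl-2-methoxy-3-(methoxymethoxy)benzene | C=Cc1cc(OCOC)c(OC)c(Br)c1 | intermediate
14 | prenyl bromide (1-bromo-3-methylbut-2-ene) | CC(C)=CCBr | starting material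
15 | [5-ethenyl-2-methoxy-3-(methoxymethoxy)phenyl]magnesium bromide (not isolated) | C=Cc1cc(OCOC)c(OC)c([Mg]Br)c1 | intermediate
16 | 5-ethenyl-2-methoxy-1-(methoxymethoxy)-3-(3-methylbut-2-en-1-yl)benzene | C=Cc1cc(OCOC)c(OC)c(CC=C(C)C)c1 | intermediate
17 | 9-{2-[4-methoxy-3-(methoxymethoxy)-5-(3-methylbut-2-en-1-yl)phenyl]ethyl}-9-borabicyclo[3.3.1]nonane (not isolated) | C(Cc1cc(OCOC)c(OC)c(CC=C(C)C)c1)B1C2CCCC1CCC2 | intermediate
18 | 2-[4-methoxy-3-(methoxymethoxy)-5-(3-methylbut-2-en-1-yl)phenyl]ethan-1-ol | OCCc1cc(OCOC)c(OC)c(CC=C(C)C)c1 | intermediate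
19 | 5-(2-bromoethyl)-2-methoxy-1-(methoxymethoxy)-3-(3-methylbut-2-en-1-yl)benzene | BrCCc1cc(OCOC)c(OC)c(CC=C(C)C)c1 | intermediate
20 | {2-[4-methoxy-3-(methoxymethoxy)-5-(3-methylbut-2-en-1-yl)phenyl]ethyl}magnesium bromide (not isolated) | Br[Mg]CCc1cc(OCOC)c(OC)c(CC=C(C)C)c1 | intermediate
21 | 1-[5,7-bis(methoxymethoxy)-2,2-dimethyl-3,4-dihydro-2H-chromen-6-yl]-3-[4-methoxy-3-(methoxymethoxy)-5-(3-methylbut-2-en-1-yl)phenyl]propan-1-ol (racemic) | OC(CCc1cc(OCOC)c(OC)c(CC=C(C)C)c1)c1c(OCOC)cc2c(c1OCOC)CCC(C)(C)O2 | intermediate
22 | 1-[5,7-bis(methoxymethoxy)-2,2-dimethyl-3,4-dihydro-2H-chromen-6-yl]-3-[4-methoxy-3-(methoxymethoxy)-5-(3-methylbut-2-en-1-yl)phenyl]propan-1-one | O=C(CCc1cc(OCOC)c(OC)c(CC=C(C)C)c1)c1c(OCOC)cc2c(c1OCOC)CCC(C)(C)O2 | intermediate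
23 | 1-(5,7-dihydroxy-2,2-dimethyl-3,4-dihydro-2H-chromen-6-yl)-3-[3-hydroxy-4-methoxy-5-(3-methylbut-2-en-1-yl)phenyl]propan-1-one (CNP0408176.0; no stereocentre) | COc1c(O)cc(CCC(=O)c2c(O)cc3c(c2O)CCC(C)(C)O3)cc1CC=C(C)C | target

Total step count: 14 (ring A branch steps 1–5, ring B branch steps 6–11, union and endgame steps 12–14).
Longest linear sequence: 9 steps (steps 6–11, then 12–14, from 10); the ring A line from 1 is 8 steps.

Steps most likely to fail

Step 5 (key step). Oxidative addition into the aryl chloride may be slow, or the catalyst may be consumed before reductive elimination, so that hydrodechlorination or slow degradation of the formyl group under hot carbonate competes with ring closure. Fallback: the same O1–C8a bond is closed without a transition metal by intramolecular nucleophilic aromatic substitution. Compound 8 is treated with NaH in DMF (0 → 60 °C); the tertiary alkoxide adds to the chlorine-bearing carbon para to the formyl group, and loss of chloride from the Meisenheimer adduct gives 9. The fallback sets out from 8 and comes back to the route at 9; it makes no new isolated compound.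

Step 3. Transmetalation at the aryl bromide, which is flanked on both sides (chlorine and a MOM ether), may be slow, so that protodebromination or stalling of the coupling takes over. Fallback: the polarity is reversed. Compound 3 undergoes bromine–magnesium exchange (i-PrMgCl·LiCl, THF, −15 → 0 °C; the chloride is untouched) to give [2-chloro-4,6-bis(methoxymethoxy)phenyl]magnesium chloride F1, which is allylated in the same flask with prenyl bromide 14 (CuI, 5 mol%) to give 1-chloro-3,5-bis(methoxymethoxy)-2-(3-methylbut-2-en-1-yl)benzene F2. Markovnikov hydration of the trisubstituted alkene under Mukaiyama conditions (Co(acac)2 cat., PhSiH3, O2, THF, rt), at a stage where no formyl group is present, should then give the tertiary alcohol. The fallback sets out from 3 and comes back at 6.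

Step 9. Radical intermediates of the magnesium insertion may attack the styrene unit (oligomerisation) or give homocoupling, and some allylation may occur at the tertiary terminus. Fallback: the prenyl group is introduced by palladium catalysis before the olefination. Compound 12 is coupled with tributyl(3-methylbut-2-en-1-yl)stannane (Stille coupling, Pd(PPh3)4, DMF, 90 °C; the allylpalladium intermediate equilibrates to its primary terminus before C–C bond formation) to give 4-methoxy-3-(methoxymethoxy)-5-(3-methylbut-2-en-1-yl)benzaldehyde F3. Wittig methylenation (Ph3PCH3Br, KOt-Bu, THF) then gives the styrene. The fallback sets out from 12 and comes back at 16.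

Further compounds
F0 | step 5 | none | none
F1 | step 3 | [2-chloro-4,6-bis(methoxymethoxy)phenyl]magnesium chloride | COCOc1cc(Cl)c([Mg]Cl)c(OCOC)c1
F2 | step 3 | 1-chloro-3,5-bis(methoxymethoxy)-2-(3-methylbut-2-en-1-yl)benzene | COCOc1cc(Cl)c(CC=C(C)C)c(OCOC)c1
F3 | step 9 | 4-methoxy-3-(methoxymethoxy)-5-(3-methylbut-2-en-1-yl)benzaldehyde | O=Cc1cc(OCOC)c(OC)c(CC=C(C)C)c1
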